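## Retrosynthetic overview

1. Target 19 comes from cis-diol 18 by acetylation of the secondary C8 hydroxyl (last step).
2. Ring A of 18 is closed last, in one operation from monocyclic pyran 15, by forming C4a–C5 and C7–C8. An acetoin unit (C5–C6–C7 with its oxygen), hung on C4a through the future C7–OH oxygen, is shifted from O to C and then closed by aldol onto the C8 aldehyde.
3. 15 comes from chloro-enal 13 and acetoin 14; 13 from dihydropyranone 12 (Vilsmeier–Haack). Ring B is formed first: 12 by 6-endo-dig oxa-Michael closure of a hydroxy-ynone made from dienyne 7 and aldehyde 8.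
4. Side chain 7 comes from (S)-2-methylbutan-1-ol 1 by Wittig and Horner–Wadsworth–Emmons homologation (the only chiral-pool stereocentre).
5. Enabling feature: in ring A the C6 ketone lies between C5 and the oxygen-bearing C7 (an embedded acetoin) and faces C4a and C8, which are 1,3-related across C8a. C4a is the vinylogous acyl carbon of the ring B enol ether (O2–C3=C4–C4a), so it takes C5 by addition–elimination while C8 takes C7 by aldol, with the C7 oxygen as a traceless tether.

Key step: step 9

Assumption: atoms are named by the isochromene numbering of the target (C1, O2, C3, C4, C4a, C5 to C8, C8a), also in precursors; the enantiomer of the ProPhenol ligand in step 9 is the one that gives the 7R,8R series.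

## Route

Step 1
Reactants: 1 (S)-2-methylbutan-1-ol; 2 2-(triphenylphosphoranylidene)propanal
Product: 4 (2E,4S)-2,4-dimethylhex-2-enal, via (S)-2-methylbutanal 3 (not isolated)
Conditions: TEMPO (cat.), PhI(OAc)2, CH2Cl2, rt; then 2, 40 °C
Reagents that add atoms: none
Why: Oxoammonium (TEMPO) oxidation gives the α-chiral aldehyde without base and the stabilised ylide traps it at once in an E-selective Wittig olefination, so the chiral-pool stereocentre (S) should be carried through unchanged.

Step 2
Reactants: 4 (2E,4S)-2,4-dimethylhex-2-enal; 5 diethyl [3-(trimethylsilyl)prop-2-yn-1-yl]phosphonate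
Product: 6 trimethyl[(3E,5E,7S)-5,7-dimethylnona-3,5-dien-1-yn-1-yl]silane
Conditions: LiN(SiMe3)2, THF, −78 °C to rt
Reagents that add atoms: none
Why: Horner–Wadsworth–Emmons olefination with the propargyl-stabilised phosphonate anion should give the new disubstituted alkene with E geometry, and the allylic stereocentre is not acidified by the reaction.

Step 3
Reactants: 6 trimethyl[(3E,5E,7S)-5,7-dimethylnona-3,5-dien-1-yn-1-yl]silane
Product: 7 (3E,5E,7S)-5,7-dimethylnona-3,5-dien-1-yne
Conditions: K2CO3 (cat.), MeOH, rt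
Reagents that add atoms: none
Why: Base-catalysed methanolysis of the alkynyl C–Si bond (protodesilylation) frees the terminal alkyne without touching any stereocentre.

Step 4
Reactants: 7 (3E,5E,7S)-5,7-dimethylnona-3,5-dien-1-yne; 8 3-[(tert-butyldimethylsilyl)oxy]propanal
Product: 9 (6E,8E,10S)-1-[(tert-butyldimethylsilyl)oxy]-8,10-dimethyldodeca-6,8-dien-4-yn-3-ol (C3 epimers)
Conditions: n-BuLi, THF, −78 °C; then 8; aq. NH4Cl
Reagents that add atoms: none
Why: 1,2-Addition of the lithium acetylide to the aldehyde; the new carbinol centre forms as a mixture that does not matter because it is oxidised in step 5.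

Step 5
Reactants: 9 (6E,8E,10S)-1-[(tert-butyldimethylsilyl)oxy]-8,10-dimethyldodeca-6,8-dien-4-yn-3-ol
Product: 10 (6E,8E,10S)-1-[(tert-butyldimethylsilyl)oxy]-8,10-dimethyldodeca-6,8-dien-4-yn-3-one
Conditions: Dess–Martin periodinane, CH2Cl2, 0 °C to rt
Reagents that add atoms: none
Why: Dess–Martin oxidation of the propargylic alcohol to the ynone under neutral conditions should leave the diene and the silyl ether intact, and it removes the undefined carbinol centre.

Step 6
Reactants: 10 (6E,8E,10S)-1-[(tert-butyldimethylsilyl)oxy]-8,10-dimethyldodeca-6,8-dien-4-yn-3-one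
Product: 12 6-[(1E,3E,5S)-3,5-dimethylhepta-1,3-dien-1-yl]-2,3-dihydro-4H-pyran-4-one, via hydroxy ynone 11 (not isolated)
Conditions: p-TsOH·H2O (cat.), MeOH, rt
Reagents that add atoms: none
Why: Acid-catalysed methanolysis of the primary silyl ether followed by 6-endo-dig oxa-Michael addition of the freed hydroxyl to the ynone β-carbon (C3) should close ring B as the cyclic vinylogous ester, with no stereocentre formed.

Step 7
Reactants: 12 6-[(1E,3E,5S)-3,5-dimethylhepta-1,3-dien-1-yl]-2,3-dihydro-4H-pyran-4-one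
Product: 13 4-chloro-6-[(1E,3E,5S)-3,5-dimethylhepta-1,3-dien-1-yl]-2H-pyran-3-carbaldehyde
Conditions: POCl3, DMF, CH2Cl2, 0 to 40 °C; then H2O
Reagents that add atoms: phosphoryl chloride O=P(Cl)(Cl)Cl; N,N-dimethylformamide CN(C)C=O; water O
Why: Vilsmeier–Haack chloroformylation turns the ketone carbon C4a into a vinyl chloride and formylates C8a, the only enolisable α-position, in the way chroman-4-ones give 4-chloro-2H-chromene-3-carbaldehydes; no stereocentre is formed.

Step 8
Reactants: 13 4-chloro-6-[(1E,3E,5S)-3,5-dimethylhepta-1,3-dien-1-yl]-2H-pyran-3-carbaldehyde; 14 3-hydroxybutan-2-one (acetoin, racemic)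
Product: 15 6-[(1E,3E,5S)-3,5-dimethylhepta-1,3-dien-1-yl]-4-[(3-oxobutan-2-yl)oxy]-2H-pyran-3-carbaldehyde (C7 epimers)
Conditions: Et3N, DABCO (cat.), CH2Cl2, 0 °C to rt
Reagents that add atoms: none
Why: Addition–elimination (vinylogous acyl substitution) at C4a of the β-chlorovinyl aldehyde by the hydroxyl of 14, with DABCO as nucleophilic catalyst, should give the vinylogous ester; the C7 epimer mixture does not matter because C7 is enolised in step 9.

Step 9
Reactants: 15 6-[(1E,3E,5S)-3,5-dimethylhepta-1,3-dien-1-yl]-4-[(3-oxobutan-2-yl)oxy]-2H-pyran-3-carbaldehyde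
Product: 18 (7R,8R,8aR)-3-[(1E,3E,5S)-3,5-dimethylhepta-1,3-dien-1-yl]-7,8-dihydroxy-7-methyl-1,7,8,8a-tetrahydro-6H-isochromen-6-one, via ketol enal 16 (not isolated), via deconjugated aldol 17 (not isolated)
Conditions: Et2Zn (20 mol %), ProPhenol (10 mol %, enantiomer giving the (7R,8R)-diol), 4 Å MS, THF, 0 to 40 °C; then aq. NH4Cl
Reagents that add atoms: none
Why: Proposed new method: the dinuclear zinc catalyst should enolise the methyl ketone of 15 at C5, which adds 5-exo-trig to C4a of the β-alkoxy enal and expels the C7 alkoxide, giving ketol 16 with the new C4a–C5 bond; this is a vinylogous O-to-C transfer whose closest precedents are the Baker–Venkataraman rearrangement and the zinc-ProPhenol enolisation of methyl ketones. The freed α-hydroxy ketone should then bind both zinc atoms as a chelated enediolate and add through C7 to the C8 aldehyde, the closest known reaction type being the direct asymmetric aldol of α-hydroxy ketones, which closes ring A by a 6-(enolendo)-exo-trig aldol to give 17. C7 and C8 are set here by the chiral pocket of the ligand, which fixes the face of the planar enediolate so that both C7 epimers of 15 converge, while a chair-like closure with the C7 methyl equatorial and the zinc-bridged O7 and O8 gauche should give the cis-diol. C8a is set last, when the C4a=C8a double bond of 17 moves into conjugation with the C6 ketone; protonation at C8a is reversible through the dienolate, so the isomer with C1 and O8 trans (both equatorial on ring A) should accumulate as 18. The step needs C5 to bond to C4a and C7 to C8: the oxygen tether leaves C5 only the 5-exo attack on C4a, the aldehyde keeps C4a activated until that bond is made, and the competing 5-exo aldol of C7 onto C8 is reversible because its product cannot dehydrate.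

Step 10
Reactants: 18 (7R,8R,8aR)-3-[(1E,3E,5S)-3,5-dimethylhepta-1,3-dien-1-yl]-7,8-dihydroxy-7-methyl-1,7,8,8a-tetrahydro-6H-isochromen-6-one
Product: 19 (7R,8R,8aR)-3-[(1E,3E,5S)-3,5-dimethylhepta-1,3-dien-1-yl]-7-hydroxy-7-methyl-6-oxo-6,7,8,8a-tetrahydro-1H-isochromen-8-yl acetate
Conditions: Ac2O, pyridine, 0 °C to rt
Reagents that add atoms: acetic anhydride CC(=O)OC(C)=O
Why: Acylation should take place only at the secondary C8 hydroxyl, which is far more reactive than the hindered tertiary C7 hydroxyl, and the weak base avoids vinylogous β-elimination of the acetate through C8a–H; no stereocentre is touched.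

## Compound list

1 | (S)-2-methylbutan-1-ol | CC[C@H](C)CO | starting material
2 | 2-(triphenylphosphoranylidene)propanal | CC(C=O)=P(c1ccccc1)(c1ccccc1)c1ccccc1 | starting material
3 | (S)-2-methylbutanal | CC[C@H](C)C=O | intermediate
4 | (2E,4S)-2,4-dimethylhex-2-enal | CC[C@H](C)/C=C(C)/C=O | intermediate
5 | diethyl [3-(trimethylsilyl)prop-2-yn-1-yl]phosphonate | CCOP(=O)(CC#C[Si](C)(C)C)OCC | starting material
6 | trimethyl[(3E,5E,7S)-5,7-dimethylnona-3,5-dien-1-yn-1-yl]silane | CC[C@H](C)/C=C(C)/C=C/C#C[Si](C)(C)C | intermediate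
7 | (3E,5E,7S)-5,7-dimethylnona-3,5-dien-1-yne | CC[C@H](C)/C=C(C)/C=C/C#C | intermediate
8 | 3-[(tert-butyldimethylsilyl)oxy]propanal | O=CCCO[Si](C)(C)C(C)(C)C | starting material
9 | (6E,8E,10S)-1-[(tert-butyldimethylsilyl)oxy]-8,10-dimethyldodeca-6,8-dien-4-yn-3-ol (C3 epimers) | CC[C@H](C)/C=C(C)/C=C/C#CC(O)CCO[Si](C)(C)C(C)(C)C | intermediate
10 | (6E,8E,10S)-1-[(tert-butyldimethylsilyl)oxy]-8,10-dimethyldodeca-6,8-dien-4-yn-3-one | CC[C@H](C)/C=C(C)/C=C/C#CC(=O)CCO[Si](C)(C)C(C)(C)C | intermediate
11 | (6E,8E,10S)-1-hydroxy-8,10-dimethyldodeca-6,8-dien-4-yn-3-one (hydroxy ynone) | CC[C@H](C)/C=C(C)/C=C/C#CC(=O)CCO | intermediate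
12 | 6-[(1E,3E,5S)-3,5-dimethylhepta-1,3-dien-1-yl]-2,3-dihydro-4H-pyran-4-one | CC[C@H](C)/C=C(C)/C=C/C1=CC(=O)CCO1 | intermediate
13 | 4-chloro-6-[(1E,3E,5S)-3,5-dimethylhepta-1,3-dien-1-yl]-2H-pyran-3-carbaldehyde | CC[C@H](C)/C=C(C)/C=C/C1=CC(Cl)=C(C=O)CO1 | intermediate
14 | 3-hydroxybutan-2-one (acetoin, racemic) | CC(O)C(C)=O | starting material
15 | 6-[(1E,3E,5S)-3,5-dimethylhepta-1,3-dien-1-yl]-4-[(3-oxobutan-2-yl)oxy]-2H-pyran-3-carbaldehyde (C7 epimers) | CC[C@H](C)/C=C(C)/C=C/C1=CC(OC(C)C(C)=O)=C(C=O)CO1 | intermediate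
16 | 6-[(1E,3E,5S)-3,5-dimethylhepta-1,3-dien-1-yl]-4-(3-hydroxy-2-oxobutyl)-2H-pyran-3-carbaldehyde (ketol enal, C7 epimers) | CC[C@H](C)/C=C(C)/C=C/C1=CC(CC(=O)C(C)O)=C(C=O)CO1 | intermediate
17 | (7R,8R)-3-[(1E,3E,5S)-3,5-dimethylhepta-1,3-dien-1-yl]-7,8-dihydroxy-7-methyl-1,5,7,8-tetrahydro-6H-isochromen-6-one (deconjugated aldol) | CC[C@H](C)/C=C(C)/C=C/C1=CC2=C(CO1)[C@@H](O)[C@@](C)(O)C(=O)C2 | intermediate
18 | (7R,8R,8aR)-3-[(1E,3E,5S)-3,5-dimethylhepta-1,3-dien-1-yl]-7,8-dihydroxy-7-methyl-1,7,8,8a-tetrahydro-6H-isochromen-6-one | CC[C@H](C)/C=C(C)/C=C/C1=CC2=CC(=O)[C@](C)(O)[C@H](O)[C@H]2CO1 | intermediate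
19 | (7R,8R,8aR)-3-[(1E,3E,5S)-3,5-dimethylhepta-1,3-dien-1-yl]-7-hydroxy-7-methyl-6-oxo-6,7,8,8a-tetrahydro-1H-isochromen-8-yl acetate | CC[C@H](C)/C=C(C)/C=C/C1=CC2=CC(=O)[C@](C)(O)[C@H](OC(C)=O)[C@H]2CO1 | target

## Step count and risks

Total step count: 10. Longest linear sequence: 10 steps (1 to 19); compounds 2, 5, 8 and 14 are bought.

Steps most likely to fail:

1. Step 9 (key step, proposed new method). The zinc enolate at C5 may add to C4a too slowly, so that the reversible aldol of C7 onto the aldehyde or binding of the catalyst by the acidic 1,5-dicarbonyl 16 stalls the cascade; retro-aldol may also erode the facial selectivity. The fallback uses known reactions, makes the two bonds in separate steps, and takes the absolute configuration from (S)-lactic acid. It sets out from 13 and comes back at 18. The lithium enolate (LDA, THF, −78 °C) of commercial (2S,5S)-2-tert-butyl-5-methyl-1,3-dioxolan-4-one should add to the aldehyde of 13 opposite to the tert-butyl group (self-regeneration of stereocentres, Zimmerman–Traxler closed transition state), which fixes C7 as R; C8 epimers would be separated. This gives the aldol adduct (2S,5R)-2-tert-butyl-5-[(R)-{4-chloro-6-[(1E,3E,5S)-3,5-dimethylhepta-1,3-dien-1-yl]-2H-pyran-3-yl}(hydroxy)methyl]-5-methyl-1,3-dioxolan-4-one F1 with the C7–C8 bond in place. MeLi (THF, −78 °C, then aqueous work-up) should open the lactone to the methyl ketone (3R,4R)-4-{4-chloro-6-[(1E,3E,5S)-3,5-dimethylhepta-1,3-dien-1-yl]-2H-pyran-3-yl}-3,4-dihydroxy-3-methylbutan-2-one F2. Intramolecular palladium-catalysed α-alkenylation of the methyl ketone by the vinyl chloride (Pd2(dba)3, P(t-Bu)3, K3PO4, toluene, 70 °C) would then form C4a–C5, and migration of the double bond into conjugation gives 18.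

2. Step 7. Electrophilic attack may occur at C4 or on the diene instead of at C8a, the 2H-pyran product may open by electrocyclic ring opening, and the acidic medium may isomerise the diene. The fallback sets out from 12 and comes back at 15, bypassing 13. Condensation of 12 with tert-butoxybis(dimethylamino)methane (toluene, 80 °C) should give the enaminone (3E)-3-[(dimethylamino)methylidene]-6-[(1E,3E,5S)-3,5-dimethylhepta-1,3-dien-1-yl]-2,3-dihydro-4H-pyran-4-one F3. O-Alkylation of this vinylogous amide with 3-bromobutan-2-one and AgOTf (CH2Cl2, 0 °C), then hydrolysis of the alkoxyvinyl iminium salt with aq. NaHCO3, should unveil the aldehyde and give 15.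

3. Step 8. The amine base may trigger intramolecular aldol of the new ether (C7 onto the aldehyde, Rap–Stoermer-type), or acetoin may add at the aldehyde instead of C4a. The fallback sets out from 13 and comes back at 15 without base in the ether-forming step. NaOMe (MeOH, 0 °C) should convert 13 into 6-[(1E,3E,5S)-3,5-dimethylhepta-1,3-dien-1-yl]-4-methoxy-2H-pyran-3-carbaldehyde F4. Acid-catalysed exchange of the vinylogous ester alkoxy group with 14 (PPTS, toluene, 4 Å MS, 60 °C, removal of methanol) would then give 15.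

Further compounds
F1 | step 9 | (2S,5R)-2-tert-butyl-5-[(R)-{4-chloro-6-[(1E,3E,5S)-3,5-dimethylhepta-1,3-dien-1-yl]-2H-pyran-3-yl}(hydroxy)methyl]-5-methyl-1,3-dioxolan-4-one | CC[C@H](C)/C=C(C)/C=C/C1=CC(Cl)=C(CO1)[C@@H](O)[C@@]2(C)O[C@H](C(C)(C)C)OC2=O
F2 | step 9 | (3R,4R)-4-{4-chloro-6-[(1E,3E,5S)-3,5-dimethylhepta-1,3-dien-1-yl]-2H-pyran-3-yl}-3,4-dihydroxy-3-methylbutan-2-one | CC[C@H](C)/C=C(C)/C=C/C1=CC(Cl)=C(CO1)[C@@H](O)[C@@](C)(O)C(C)=O
F3 | step 7 | (3E)-3-[(dimethylamino)methylidene]-6-[(1E,3E,5S)-3,5-dimethylhepta-1,3-dien-1-yl]-2,3-dihydro-4H-pyran-4-one | CC[C@H](C)/C=C(C)/C=C/C1=CC(=O)/C(=C/N(C)C)CO1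
F4 | step 8 | 6-[(1E,3E,5S)-3,5-dimethylhepta-1,3-dien-1-yl]-4-methoxy-2H-pyran-3-carbaldehyde | CC[C@H](C)/C=C(C)/C=C/C1=CC(OC)=C(C=O)CO1
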